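**Plan**

- Cuts, in retrosynthetic order: (1) the C9–C11 bond between ring B and the side chain, giving a bicyclic C14 enol triflate and a C6 alkylzinc; (2) the C4–C5 and C9–C10 ring bonds together, giving an acyclic trienylsilane made from (E)-geranylacetone; (3) in the side chain, the bond from C11 to the carboxyl carbon of a linalool-derived acid.
- Forward: rings A and B form in one bromonium-initiated bicyclisation (C4–C5 first, then C9–C10, with silicon leaving from C9). C9 is then oxidised to the ketone and converted to the enol triflate. The side chain is cut out of (R)-linalool, the halves are joined at C9–C11, and desilylation ends the route.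
- Enabling feature: ring-B carbon C9 lies between the quaternary C10 and C8, so a C9 ketone has only one enolisable position (C8–H) and its triflate fixes the tetrasubstituted C8=C9 alkene. The ring-A C3–Br is an equatorial neopentyl C(sp3)–Br that Pd(0) and RZnI should leave alone, and C11 is a primary carbon γ to the C13 oxygen, so its organozinc cannot β-eliminate.
- Stereochemistry: C3, C5 and C10 come from catalyst-controlled Br+ transfer and chair–chair folding of the (E)-alkene (trans-decalin, equatorial Br cis to the C10 methyl). C13 comes from (R)-(−)-linalool and is not touched.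

Key step: step 10

Remark: labdane numbering is used throughout; (E)-geranylacetone and (R)-(−)-linalool are taken as commercial in isomerically and enantiomerically enriched form, and the catalyst antipode in step 2 is the one that leads to the 3R series.

**Route**

Step 1
Reactants: 1 (E)-geranylacetone
Product: 2 trimethyl[(5E)-2,6,10-trimethylundeca-1,5,9-trien-1-yl]silane (1E/1Z mixture)
Conditions: Cp2Ti(CH2SiMe3)2, toluene, 110 °C
Reagents that add atoms: bis(cyclopentadienyl)bis(trimethylsilylmethyl)titanium, C[Si](C)(C)C[Ti](C[Si](C)(C)C)(C1C=CC=C1)C1C=CC=C1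
Why: Thermolysis of the dialkyltitanocene gives a titanium silylmethylidene that olefinates the methyl ketone without enolising it (Petasis-type carbonyl olefination); both vinylsilane geometries carry silicon on the future C9 and are usable.

Step 2
Reactants: 2 trienylsilane
Product: 3 ent-3β-bromo-11-nordrim-8-ene (trans-decalin with 4,4,8,10-tetramethyl, C8=C9 alkene, equatorial 3-Br cis to the C10 methyl)
Conditions: DBDMH (1.05 equiv), chiral BINOL-derived thiophosphoramide Lewis base (10 mol %), toluene/CH2Cl2, −78 °C; aq. Na2S2O3
Reagents that add atoms: 1,3-dibromo-5,5-dimethylhydantoin (DBDMH), CC1(C)N(Br)C(=O)N(Br)C1=O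
Why: Proposed new method: the P=S Lewis base takes Br+ from DBDMH and delivers it to one enantiotopic face of the terminal Me2C=CH alkene (the least hindered of the three trisubstituted alkenes), C5 of the (E)-alkene attacks C4 anti to bromine through a chair–chair fold (C4–C5 bond, equatorial Br, trans fusion), and the tertiary C10 cation is captured by the silicon-bearing vinylsilane carbon (C9–C10 bond, β-silyl-stabilised C8 cation), whose loss of Me3Si+ places the alkene at C8=C9 without releasing acid; the closest known reaction types are the Lewis-base-catalysed enantioselective bromocyclisation of arene-terminated geranyl polyenes and the vinylsilane-terminated cation–olefin cyclisation, the new element being their combination, with the enantio-determining bromonium transfer expected to be independent of the remote terminator.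

Step 3
Reactants: 3 ent-3β-bromo-11-nordrim-8-ene
Product: 5 ent-3β-bromo-11-nor-8αH-driman-9α-ol (9-OH trans and 8-methyl cis to the C10 methyl), via alkylborane 4 (not isolated)
Conditions: BH3·THF, THF, 0 °C to rt; then NaOH, H2O2, 0 °C
Reagents that add atoms: hydrogen peroxide, OO
Why: Hydroboration–oxidation puts boron on the less substituted C9 of the trisubstituted alkene by syn addition from the face opposite the axial C10 methyl, which sets C8 and C9; both centres are erased again in steps 4 and 5.

Step 4
Reactants: 5 ent-3β-bromo-11-nor-8αH-driman-9α-ol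
Product: 6 ent-3β-bromo-11-nor-8αH-driman-9-one
Conditions: Dess–Martin periodinane, NaHCO3, CH2Cl2, rt
Reagents that add atoms: none
Why: Dess–Martin oxidation converts the hindered secondary alcohol to the ketone under buffered, non-basic conditions that leave the C3 bromide alone; the C8 configuration is of no consequence.

Step 5
Reactants: 6 ent-3β-bromo-11-nor-8αH-driman-9-one
Product: 8 ent-3β-bromo-11-nordrim-8-en-9-yl trifluoromethanesulfonate, via potassium enolate 7 (not isolated)
Conditions: KHMDS, THF, −78 to 0 °C; PhNTf2, −78 °C to rt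
Reagents that add atoms: N-phenylbis(trifluoromethanesulfonimide), O=S(=O)(N(c1ccccc1)S(=O)(=O)C(F)(F)F)C(F)(F)F
Why: Because C10 is quaternary the ketone can be deprotonated only at C8–H, so O-triflation of the enolate (enol triflate formation) fixes the C8=C9 alkene; the equatorial bromide has no anti-periplanar hydrogen and should resist E2.

Step 6
Reactants: 9 (R)-(−)-linalool
Product: 10 triethyl{[(3R)-3,7-dimethylocta-1,6-dien-3-yl]oxy}silane
Conditions: TESOTf, 2,6-lutidine, CH2Cl2, −78 to 0 °C
Reagents that add atoms: triethylsilyl trifluoromethanesulfonate, CC[Si](CC)(CC)OS(=O)(=O)C(F)(F)F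
Why: Silylation of the tertiary allylic alcohol with the silyl triflate and a hindered base protects the C13 oxygen; the stereocentre comes unchanged from the chiral pool.

Step 7
Reactants: 10 linalool TES ether
Product: 11 (4R)-4-methyl-4-(triethylsilyloxy)hex-5-enal
Conditions: O3 (1 equiv, Sudan III end point), CH2Cl2/MeOH, −78 °C; then Me2S, −78 °C to rt
Reagents that add atoms: ozone, [O-][O+]=O
Why: In this ozonolysis the electron-rich trisubstituted alkene should react far faster than the monosubstituted vinyl group next to the silyloxy-bearing quaternary carbon, so one equivalent of ozone cleaves only the isopropylidene end.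

Step 8
Reactants: 11 (4R)-4-methyl-4-(triethylsilyloxy)hex-5-enal
Product: 12 (4R)-4-methyl-4-(triethylsilyloxy)hex-5-enoic acid
Conditions: NaClO2, NaH2PO4, 2-methyl-2-butene, t-BuOH/H2O, 0 °C to rt
Reagents that add atoms: sodium chlorite, [Na+].[O-]Cl=O
Why: Pinnick oxidation takes the aldehyde to the acid under buffered conditions, with 2-methyl-2-butene scavenging HOCl so that the vinyl group and silyl ether survive.

Step 9
Reactants: 12 (4R)-4-methyl-4-(triethylsilyloxy)hex-5-enoic acid
Product: 14 (3R)-5-iodo-3-methyl-3-(triethylsilyloxy)pent-1-ene, via Barton ester 13 (not isolated)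
Conditions: N-hydroxypyridine-2-thione, DCC, DMAP (cat.), CH2Cl2, dark, 0 °C to rt; then CHI3, hν (tungsten lamp), rt
Reagents that add atoms: iodoform, IC(I)I
Why: In this Barton decarboxylative iodination the thiohydroxamate ester fragments under visible light to the primary C11 radical, which abstracts iodine from iodoform; this removes the surplus linalool carbon without touching the quaternary C13.

Step 10
Reactants: 8 ent-3β-bromo-11-nordrim-8-en-9-yl trifluoromethanesulfonate; 14 (3R)-5-iodo-3-methyl-3-(triethylsilyloxy)pent-1-ene
Product: 16 (3R,5S,10R,13R)-3-bromo-13-(triethylsilyloxy)labda-8,14-diene, via alkylzinc iodide 15 (not isolated)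
Conditions: 14, Zn dust (TMSCl/1,2-dibromoethane activated), LiCl, THF, 40 °C; filtered solution added to 8, PdCl2(dppf) (5 mol %), THF/NMP, 60 °C
Reagents that add atoms: none
Why: Pd(0) inserts into the C9–OTf bond of 8, the primary alkyl group of 15 moves from zinc to palladium, and reductive elimination forms the C9–C11 bond (Negishi alkyl–alkenyl cross-coupling). The closest known reaction type is the Pd-catalysed coupling of alkylzinc halides with tetrasubstituted cycloalkenyl triflates that sit next to a quaternary carbon (2,6,6-trimethylcyclohexenyl triflate type). No ring is closed and no stereocentre is formed: C3, C5 and C10 arrive with 8 and C13 with 15, and none lies at a reacting centre. The position of the tetrasubstituted alkene is dictated by the triflate, which could only form toward C8. The step needs selectivity for C(sp2)–OTf over the C3–Br bond and reductive elimination faster than β-hydride elimination: the bromide is an equatorial secondary neopentyl C(sp3)–Br that neither Pd(0)/dppf nor the organozinc should attack, the wide-bite-angle ligand speeds reductive elimination, and the silyl ether sits γ to zinc so the reagent cannot β-eliminate.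

Step 11
Reactants: 16 (3R,5S,10R,13R)-3-bromo-13-(triethylsilyloxy)labda-8,14-diene
Product: 17 (3R,5S,10R,13R)-3-bromolabda-8,14-dien-13-ol
Conditions: TBAF, THF, 0 °C to rt
Reagents that add atoms: none
Why: Fluoride cleaves the Si–O bond (desilylation) without acid, so the ionisable tertiary allylic alcohol and the C3 bromide should survive.

**Compound list**

1 | (E)-geranylacetone, (5E)-6,10-dimethylundeca-5,9-dien-2-one | CC(C)=CCC/C(C)=C/CCC(C)=O | starting material
2 | trimethyl[(5E)-2,6,10-trimethylundeca-1,5,9-trien-1-yl]silane (1E/1Z mixture) | CC(C)=CCC/C(C)=C/CCC(C)=C[Si](C)(C)C | intermediate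
3 | ent-3β-bromo-11-nordrim-8-ene | C1=C(C)CC[C@@H]2C(C)(C)[C@H](Br)CC[C@@]12C | intermediate
4 | alkylborane, ent-3β-bromo-11-nor-8αH-driman-9α-ylborane (not isolated) | B[C@H]1[C@H](C)CC[C@@H]2C(C)(C)[C@H](Br)CC[C@@]12C | intermediate
5 | ent-3β-bromo-11-nor-8αH-driman-9α-ol | O[C@H]1[C@H](C)CC[C@@H]2C(C)(C)[C@H](Br)CC[C@@]12C | intermediate
6 | ent-3β-bromo-11-nor-8αH-driman-9-one | O=C1[C@H](C)CC[C@@H]2C(C)(C)[C@H](Br)CC[C@@]12C | intermediate
7 | potassium enolate of 6 (C8=C9, not isolated) | [K+].[O-]C1=C(C)CC[C@@H]2C(C)(C)[C@H](Br)CC[C@@]12C | intermediate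
8 | ent-3β-bromo-11-nordrim-8-en-9-yl trifluoromethanesulfonate | FC(F)(F)S(=O)(=O)OC1=C(C)CC[C@@H]2C(C)(C)[C@H](Br)CC[C@@]12C | intermediate
9 | (R)-(−)-linalool, (3R)-3,7-dimethylocta-1,6-dien-3-ol | C=C[C@](C)(O)CCC=C(C)C | starting material
10 | triethyl{[(3R)-3,7-dimethylocta-1,6-dien-3-yl]oxy}silane | C=C[C@](C)(O[Si](CC)(CC)CC)CCC=C(C)C | intermediate
11 | (4R)-4-methyl-4-(triethylsilyloxy)hex-5-enal | C=C[C@](C)(O[Si](CC)(CC)CC)CCC=O | intermediate
12 | (4R)-4-methyl-4-(triethylsilyloxy)hex-5-enoic acid | C=C[C@](C)(O[Si](CC)(CC)CC)CCC(=O)O | intermediate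
13 | Barton ester, 1-{[(4R)-4-methyl-4-(triethylsilyloxy)hex-5-enoyl]oxy}pyridine-2(1H)-thione (not isolated) | C=C[C@](C)(O[Si](CC)(CC)CC)CCC(=O)ON1C=CC=CC1=S | intermediate
14 | (3R)-5-iodo-3-methyl-3-(triethylsilyloxy)pent-1-ene | C=C[C@](C)(O[Si](CC)(CC)CC)CCI | intermediate
15 | [(3R)-3-methyl-3-(triethylsilyloxy)pent-4-en-1-yl]zinc iodide (not isolated) | C=C[C@](C)(O[Si](CC)(CC)CC)CC[Zn]I | intermediate
16 | (3R,5S,10R,13R)-3-bromo-13-(triethylsilyloxy)labda-8,14-diene | C=C[C@](C)(O[Si](CC)(CC)CC)CCC1=C(C)CC[C@@H]2C(C)(C)[C@H](Br)CC[C@@]12C | intermediate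
17 | (3R,5S,10R,13R)-3-bromolabda-8,14-dien-13-ol | C=C[C@](C)(O)CCC1=C(C)CC[C@@H]2C(C)(C)[C@H](Br)CC[C@@]12C | target

**Count and risks**

Total steps: 11. Longest linear sequence: 7 (steps 1–5, 10, 11).

Steps most likely to fail:

1. Step 2 (Proposed new method). Bromonium transfer may discriminate poorly between the two alkene faces, may go to the silyl-substituted or internal alkene (bromodesilylation, wrong initiation site), or the second ring closure may stall. Fallback, from 2 and back at 5: cyclise 2 without catalyst control using an achiral bromenium reagent of the kind established for racemic bromopolyene cyclisation (Et2SBr·SbCl5Br, MeNO2, −25 °C), which gives 3 together with its mirror image ent-3 F1. Hydroboration–oxidation as in step 3 then gives 5 and, through the enantiomeric alkylborane ent-4 F2, the alcohol ent-5 F3. Acylation with (1S)-(−)-camphanic chloride (DMAP, pyridine, CH2Cl2) gives the diastereomeric esters, the camphanate of 5 F4 and the camphanate of ent-5 F5, which are separated by chromatography or crystallisation. Saponification of F4 (LiOH, THF/MeOH/H2O) returns enantiopure 5.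

2. Step 10. Oxidative addition and transmetalation at the congested C9 may be slow, which would let S–O cleavage of the triflate (back to the ketone) or β-hydride elimination of the alkylpalladium take over. Fallback, from 8 and 14 and back at 16: Miyaura borylation of 8 (B2pin2, PdCl2(PPh3)2/PPh3, KOPh, toluene, 50 °C) gives the alkenyl pinacol boronate F6. Iodine–lithium exchange on 14 (t-BuLi, Et2O, −78 °C) gives the alkyllithium F7. Addition of F7 to F6 gives the lithium boronate complex F8, and I2 followed by NaOMe (Zweifel olefination: 1,2-migration of the C11 alkyl group from boron to C9, then B/I elimination) gives 16 with no transition metal in the bond-forming event.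

3. Step 9. The radical chain may be diverted by iodine-atom-transfer addition of iodoform-derived radicals to the vinyl group, or the thiohydroxamate ester may decompose before photolysis. Fallback, from 11 and back at 14: TBSOTf/Et3N gives the silyl enol ether F9. Ozonolysis of its enol ether double bond (far more electron-rich than the vinyl group; CH2Cl2/MeOH, −78 °C) gives the one-carbon-shorter aldehyde F10, which is reduced in the same flask (NaBH4) to the primary alcohol F11. PPh3/I2/imidazole (Appel-type iodination) then gives 14.

Further compounds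
F1 | step 2 | ent-3, mirror image of 3 | C1=C(C)CC[C@H]2C(C)(C)[C@@H](Br)CC[C@]12C
F2 | step 2 | ent-4, mirror image of alkylborane 4 (not isolated) | B[C@@H]1[C@@H](C)CC[C@H]2C(C)(C)[C@@H](Br)CC[C@]12C
F3 | step 2 | ent-5, mirror image of 5 | O[C@@H]1[C@@H](C)CC[C@H]2C(C)(C)[C@@H](Br)CC[C@]12C
F4 | step 2 | (1S)-camphanate ester of 5 | O=C(O[C@H]1[C@H](C)CC[C@@H]2C(C)(C)[C@H](Br)CC[C@@]12C)[C@@]12CC[C@@](C)(C(=O)O1)C2(C)C
F5 | step 2 | (1S)-camphanate ester of ent-5 | O=C(O[C@@H]1[C@@H](C)CC[C@H]2C(C)(C)[C@@H](Br)CC[C@]12C)[C@@]12CC[C@@](C)(C(=O)O1)C2(C)C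
F6 | step 10 | 2-(ent-3β-bromo-11-nordrim-8-en-9-yl)-4,4,5,5-tetramethyl-1,3,2-dioxaborolane | CC1(C)OB(OC1(C)C)C1=C(C)CC[C@@H]2C(C)(C)[C@H](Br)CC[C@@]12C
F7 | step 10 | [(3R)-3-methyl-3-(triethylsilyloxy)pent-4-en-1-yl]lithium | C=C[C@](C)(O[Si](CC)(CC)CC)CC[Li]
F8 | step 10 | lithium boronate complex of F6 and F7 | [Li+].C=C[C@](C)(O[Si](CC)(CC)CC)CC[B-]1(OC(C)(C)C(C)(C)O1)C1=C(C)CC[C@@H]2C(C)(C)[C@H](Br)CC[C@@]12C
F9 | step 9 | tert-butyldimethylsilyl enol ether of 11 (E/Z) | C=C[C@](C)(O[Si](CC)(CC)CC)CC=CO[Si](C)(C)C(C)(C)C
F10 | step 9 | (3R)-3-methyl-3-(triethylsilyloxy)pent-4-enal | C=C[C@](C)(O[Si](CC)(CC)CC)CC=O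
F11 | step 9 | (3R)-3-methyl-3-(triethylsilyloxy)pent-4-en-1-ol | C=C[C@](C)(O[Si](CC)(CC)CC)CCO
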